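**Retrosynthetic overview**
- The last step is MOM removal. The pyran ring (O1–C2) is the only ring made; it is closed by an invertive Mitsunobu reaction of an (S)-benzylic alcohol onto the one free A-ring phenol. Both benzene rings are bought.
- The (S)-alcohol comes from Ru-catalysed asymmetric transfer hydrogenation of a 1,3-diarylpropan-1-one.
- Key disconnection C4–C4a: the ketone comes from a ketone homoenolate (C4 nucleophile, released from 1-(3,5-dimethoxyphenyl)cyclopropanol) and an A-ring o-iodophenol (aryl electrophile) under Pd catalysis.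
- The cyclopropanol comes from methyl 3,5-dimethoxybenzoate (Kulinkovich). The iodophenol comes from phloroglucinol: bis-MOM ether, prenylation between the two OMOM groups by directed metalation, then iodination ortho to the free OH, with regiochemistry fixed by symmetry at each stage.

Assumption: the SMILES is read as the (2R)-flavan; MOMCl, prenyl bromide and the Pd/Ru catalysts are bought.

**Step 1**
Reactants: 1 phloroglucinol (benzene-1,3,5-triol)
Product: 2 3,5-bis(methoxymethoxy)phenol
Conditions: NaH (2.0 equiv), MOMCl (2.0 equiv), DMF, 0 °C to rt; chromatography (mono- and tris-ethers recycled)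
Reagents that add atoms: chloromethyl methyl ether (MOMCl), COCCl
Why: Statistical Williamson-type O-alkylation (MOM acetal formation) of the C3-symmetric triol with two equivalents of electrophile gives the bis-ether as the main fraction with no regiochemical question, and the one OH left free is the future ring oxygen O1.

**Step 2**
Reactants: 2 3,5-bis(methoxymethoxy)phenol
Product: 4 3,5-bis(methoxymethoxy)-4-(3-methylbut-2-en-1-yl)phenol, via C4-lithiated lithium phenoxide 3 (not isolated)
Conditions: n-BuLi (2.2 equiv), THF, 0 °C, 1 h; CuI (10 mol %), prenyl bromide (1.05 equiv), −78 to 0 °C; H2O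
Reagents that add atoms: 1-bromo-3-methylbut-2-ene (prenyl bromide), CC(C)=CCBr; n-butyllithium, [Li]CCCC (lithium only in intermediate 3, none in 4)
Why: Directed ortho-metalation: after O–H deprotonation the second equivalent of n-BuLi lithiates the only position flanked by two chelating OMOM groups, and Cu-catalysed SN2 allylation with prenyl bromide puts the prenyl group between the two oxygens that become O5 and O7.

**Step 3**
Reactants: 4 3,5-bis(methoxymethoxy)-4-(3-methylbut-2-en-1-yl)phenol
Product: 5 2-iodo-3,5-bis(methoxymethoxy)-4-(3-methylbut-2-en-1-yl)phenol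
Conditions: I2 (1.0 equiv), NaHCO3, THF–H2O (1:1), 0 °C
Reagents that add atoms: iodine, II
Why: Electrophilic aromatic iodination of the phenoxide, where the two remaining ring positions are equivalent and ortho to the free OH, so mono-iodination can give only one regioisomer and the very electron-rich ring reacts much faster than the isolated trisubstituted alkene.

**Step 4**
Reactants: 6 methyl 3,5-dimethoxybenzoate
Product: 7 1-(3,5-dimethoxyphenyl)cyclopropan-1-ol
Conditions: EtMgBr (2.5 equiv, slow addition), Ti(OiPr)4 (20 mol %), THF–Et2O, 0 °C to rt; aq. NH4Cl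
Reagents that add atoms: ethylmagnesium bromide, CC[Mg]Br
Why: Kulinkovich cyclopropanation, in which the titanium-bound 1,2-dicarbanion equivalent generated from EtMgBr adds twice to the ester carbonyl to give the 1-arylcyclopropanol, the stored form of the B-ring ketone homoenolate.

**Step 5**
Reactants: 5 2-iodo-3,5-bis(methoxymethoxy)-4-(3-methylbut-2-en-1-yl)phenol; 7 1-(3,5-dimethoxyphenyl)cyclopropan-1-ol
Product: 8 1-(3,5-dimethoxyphenyl)-3-[6-hydroxy-2,4-bis(methoxymethoxy)-3-(3-methylbut-2-en-1-yl)phenyl]propan-1-one
Conditions: Pd(OAc)2 (5 mol %), XPhos (10 mol %), Cs2CO3 (2.5 equiv), toluene, 80 °C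
Reagents that add atoms: none
Why: Pd-catalysed ring-opening cross-coupling of a cyclopropanol (ketone homoenolate arylation): oxidative addition into C–I, alkoxide exchange and strain-releasing β-carbon elimination make C4 a palladium-bound nucleophile that reductively eliminates onto the aryl carbon, joining the enone β-carbon and an aryl halide carbon (both normally electrophilic) and delivering C2 at the ketone level, while the bulky biaryl phosphine suppresses β-hydride elimination.

**Step 6**
Reactants: 8 1-(3,5-dimethoxyphenyl)-3-[6-hydroxy-2,4-bis(methoxymethoxy)-3-(3-methylbut-2-en-1-yl)phenyl]propan-1-one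
Product: 9 (1S)-1-(3,5-dimethoxyphenyl)-3-[6-hydroxy-2,4-bis(methoxymethoxy)-3-(3-methylbut-2-en-1-yl)phenyl]propan-1-ol
Conditions: RuCl[(S,S)-TsDPEN](p-cymene) (1 mol %), HCO2H–Et3N (5:2), CH2Cl2, 28 °C
Reagents that add atoms: none
Why: Noyori–Ikariya asymmetric transfer hydrogenation of an aryl alkyl ketone, where the (S,S)-catalyst gives the (S)-carbinol (same sense as acetophenone to (S)-1-phenylethanol) and so sets the only stereocentre, leaving the alkene, MOM ethers and free phenol untouched.

**Step 7**
Reactants: 9 (1S)-1-(3,5-dimethoxyphenyl)-3-[6-hydroxy-2,4-bis(methoxymethoxy)-3-(3-methylbut-2-en-1-yl)phenyl]propan-1-ol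
Product: 10 (2R)-2-(3,5-dimethoxyphenyl)-5,7-bis(methoxymethoxy)-6-(3-methylbut-2-en-1-yl)-3,4-dihydro-2H-chromene
Conditions: PPh3 (1.5 equiv), DIAD (1.5 equiv), THF, 0 °C to rt
Reagents that add atoms: none
Why: Intramolecular Mitsunobu etherification, in which the single free phenol displaces the activated benzylic oxygen in a 6-exo SN2 closure with inversion ((S)-alcohol to (2R)-flavan), and the meta-methoxy groups do not stabilise a benzylic cation, so SN1 leakage is not expected.

**Step 8**
Reactants: 10 (2R)-2-(3,5-dimethoxyphenyl)-5,7-bis(methoxymethoxy)-6-(3-methylbut-2-en-1-yl)-3,4-dihydro-2H-chromene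
Product: 11 (2R)-2-(3,5-dimethoxyphenyl)-6-(3-methylbut-2-en-1-yl)-3,4-dihydro-2H-chromene-5,7-diol
Conditions: 3 M aq. HCl (5 equiv), MeOH, 40 °C, monitored and stopped at full conversion
Reagents that add atoms: none
Why: Acid-catalysed transacetalisation (MOM cleavage) in methanol frees both phenols under conditions mild enough to leave the C2 benzylic ether stereocentre and the aryl methyl ethers intact and to keep the prenyl group from cyclising onto a neighbouring OH.

**Compound list**
1 | phloroglucinol (benzene-1,3,5-triol) | Oc1cc(O)cc(O)c1 | starting material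
2 | 3,5-bis(methoxymethoxy)phenol | COCOc1cc(O)cc(OCOC)c1 | intermediate
3 | lithium 4-lithio-3,5-bis(methoxymethoxy)phenolate (not isolated) | COCOc1cc(O[Li])cc(OCOC)c1[Li] | intermediate
4 | 3,5-bis(methoxymethoxy)-4-(3-methylbut-2-en-1-yl)phenol | COCOc1cc(O)cc(OCOC)c1CC=C(C)C | intermediate
5 | 2-iodo-3,5-bis(methoxymethoxy)-4-(3-methylbut-2-en-1-yl)phenol | COCOc1cc(O)c(I)c(OCOC)c1CC=C(C)C | intermediate
6 | methyl 3,5-dimethoxybenzoate | COC(=O)c1cc(OC)cc(OC)c1 | starting material
7 | 1-(3,5-dimethoxyphenyl)cyclopropan-1-ol | COc1cc(OC)cc(C2(O)CC2)c1 | intermediate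
8 | 1-(3,5-dimethoxyphenyl)-3-[6-hydroxy-2,4-bis(methoxymethoxy)-3-(3-methylbut-2-en-1-yl)phenyl]propan-1-one | COc1cc(OC)cc(C(=O)CCc2c(O)cc(OCOC)c(CC=C(C)C)c2OCOC)c1 | intermediate
9 | (1S)-1-(3,5-dimethoxyphenyl)-3-[6-hydroxy-2,4-bis(methoxymethoxy)-3-(3-methylbut-2-en-1-yl)phenyl]propan-1-ol | COc1cc(OC)cc([C@@H](O)CCc2c(O)cc(OCOC)c(CC=C(C)C)c2OCOC)c1 | intermediate
10 | (2R)-2-(3,5-dimethoxyphenyl)-5,7-bis(methoxymethoxy)-6-(3-methylbut-2-en-1-yl)-3,4-dihydro-2H-chromene | COc1cc(OC)cc([C@H]2CCc3c(cc(OCOC)c(CC=C(C)C)c3OCOC)O2)c1 | intermediate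
11 | (2R)-2-(3,5-dimethoxyphenyl)-6-(3-methylbut-2-en-1-yl)-3,4-dihydro-2H-chromene-5,7-diol (CNP0147692.1) | COc1cc(OC)cc([C@H]2CCc3c(cc(O)c(CC=C(C)C)c3O)O2)c1 | target

**Step count and risks**

Total step count: 8. Longest linear sequence: 7 steps (1 → 2 → 4 → 5 → 8 → 9 → 10 → 11; steps 1, 2, 3, 5, 6, 7, 8), with step 4 as a one-step side branch.

The three steps most likely to fail:

Step 5 (key coupling). The aryl iodide is electron-rich, flanked by two oxygens and carries a free phenol. Slow oxidative addition and β-hydride elimination of the ring-opened palladium alkyl could give mainly de-iodinated 4 and enone. The fallback makes the same C4–C4a bond by conjugate arylation. It sets out from cyclopropanol 7 and iodophenol 5. Cyclopropanol 7 is opened oxidatively (Pd(OAc)2 cat., pyridine, O2, toluene, 80 °C) to 1-(3,5-dimethoxyphenyl)prop-2-en-1-one F1. Iodophenol 5 is then added to this enone in a reductive Heck hydroarylation (Pd(OAc)2, HCO2Na, Bu4NCl, DMF, 60 °C). The fallback comes back to the route at ketone 8.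

Step 2 (prenylation via the dianion). The lithium phenoxide may slow or misdirect the ring lithiation, and O-prenylation can compete. The fallback masks the phenol with a bulky, non-directing silyl group so that a mono-anion is alkylated. It sets out from phenol 2, which is silylated (TIPSCl, imidazole, DMF) to [3,5-bis(methoxymethoxy)phenoxy]tri(propan-2-yl)silane F2. This is lithiated with n-BuLi (1.1 equiv, THF, 0 °C) to [2,6-bis(methoxymethoxy)-4-{[tri(propan-2-yl)silyl]oxy}phenyl]lithium F3. Cu-catalysed reaction with prenyl bromide gives [3,5-bis(methoxymethoxy)-4-(3-methylbut-2-en-1-yl)phenoxy]tri(propan-2-yl)silane F4. Desilylation with TBAF in THF comes back to the route at phenol 4.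

Step 8 (MOM cleavage next to the prenyl group). Protic acid can cyclise the prenyl group onto a freed ortho OH to give a 2,2-dimethylpyran by-product. The fallback avoids protic acid by exchanging the protecting group. It sets out from flavan 10, whose aryl MOM ethers are converted with TMSOTf and 2,2'-bipyridyl (MeCN, 0 °C) into the silyl ethers, giving (2R)-2-(3,5-dimethoxyphenyl)-6-(3-methylbut-2-en-1-yl)-5,7-bis(trimethylsilyloxy)-3,4-dihydro-2H-chromene F5. Hydrolysis with water at neutral pH comes back to the route at target 11.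

**Further compounds**
F1 | step 5 | 1-(3,5-dimethoxyphenyl)prop-2-en-1-one | COc1cc(OC)cc(C(=O)C=C)c1
F2 | step 2 | [3,5-bis(methoxymethoxy)phenoxy]tri(propan-2-yl)silane | COCOc1cc(O[Si](C(C)C)(C(C)C)C(C)C)cc(OCOC)c1
F3 | step 2 | [2,6-bis(methoxymethoxy)-4-{[tri(propan-2-yl)silyl]oxy}phenyl]lithium | COCOc1cc(O[Si](C(C)C)(C(C)C)C(C)C)cc(OCOC)c1[Li]
F4 | step 2 | [3,5-bis(methoxymethoxy)-4-(3-methylbut-2-en-1-yl)phenoxy]tri(propan-2-yl)silane | COCOc1cc(O[Si](C(C)C)(C(C)C)C(C)C)cc(OCOC)c1CC=C(C)C
F5 | step 8 | (2R)-2-(3,5-dimethoxyphenyl)-6-(3-methylbut-2-en-1-yl)-5,7-bis(trimethylsilyloxy)-3,4-dihydro-2H-chromene | COc1cc(OC)cc([C@H]2CCc3c(cc(O[Si](C)(C)C)c(CC=C(C)C)c3O[Si](C)(C)C)O2)c1
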